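**Plan**
Numbering is that of the 6-oxabicyclo[3.2.1]octane-7,8-dione core (C1 prenylated bridgehead, C2, C3, C4 gem-dimethyl, C5 acylated bridgehead, O6, C7 lactone carbonyl, C8 ketone). The enabling feature is that C4, C3 and C2 are a 1,1-dimethylallyl group on C5 of the furan-2,4-dione ring (O6, C7, C1, C8, C5), so its CH2 terminus C2 lies within reach of C1, which sits between the C7 and C8 carbonyls and can hold a radical.
Retrosynthesis: (a) the C3 side chain, by cross-metathesis back to allyl and then the C3–allyl bond back to a C3 bromide; (b) C1–C2, opening the cyclohexanone ring by reversal of a bromine-transfer radical closure; (c) C1–Br; (d) C1–C8 (Dieckmann) and the O6–C7 ester bond; (e) C5–C4, by prenyl transfer to a 2,3-diketoester.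
Forward: diketoester, C5 carbinol, O-acylation, lactone ring, bromide at C1, cyclohexanone ring through C1–C2, then the C3 prenyl group in two steps; the sequence is fully linear.
Stereochemistry: C5 from the chiral complex [Cu(tBu-box)](SbF6)2 in step 3; C1 follows from C5 because the three-carbon tether can bridge only one face of the lactone; C3 from capture of the C3 radical anti to the O6–C7 bridge.

Key step: step 7

Assumption: in step 3 the ligand (tBu-box = 2,2'-(propane-2,2-diyl)bis[4-tert-butyl-4,5-dihydro-1,3-oxazole]) is used on the premise that the diketoester binds copper through its central ketone and ester carbonyl as pyruvate esters do, and the enantiomer taken is the one that exposes the si face and leads to (R)-6; the sense is to be confirmed on the first batch.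

**Step 1**
Reactants: 1 methyl 4-methyl-3-oxopentanoate
Product: 2 methyl 2-diazo-4-methyl-3-oxopentanoate
Conditions: p-ABSA, Et3N, MeCN, 0 °C to rt
Reagents that add atoms: 4-acetamidobenzenesulfonyl azide (p-ABSA), CC(=O)Nc1ccc(cc1)S(=O)(=O)N=[N+]=[N-]
Why: Regitz diazo transfer, in which the triethylammonium enolate of the β-keto ester attacks the terminal nitrogen of the sulfonyl azide and the sulfonamide is expelled; no stereocentre is involved.

**Step 2**
Reactants: 2 methyl 2-diazo-4-methyl-3-oxopentanoate
Product: 3 methyl 4-methyl-2,3-dioxopentanoate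
Conditions: dimethyldioxirane, acetone, 0 °C to rt, then evaporation
Reagents that add atoms: dimethyldioxirane, CC1(C)OO1
Why: Oxygen-atom transfer from the dioxirane to the diazo carbon with loss of N2 is a known route to vicinal tricarbonyl compounds and leaves 3 anhydrous, which matters because the hydrate would block the Lewis acid of step 3.

**Step 3**
Reactants: 3 methyl 4-methyl-2,3-dioxopentanoate; 4 trimethyl(3-methylbut-2-en-1-yl)silane
Product: 6 methyl (2R)-2-hydroxy-4-methyl-2-(2-methylbut-3-en-2-yl)-3-oxopentanoate, via trimethylsilyl ether 5 (not isolated)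
Conditions: [Cu(tBu-box)](SbF6)2 (10 mol%, the enantiomer that gives the (2R) product), 4 Å MS, CH2Cl2, −40 to 0 °C; then 1 M HCl, THF, rt
Reagents that add atoms: none
Why: Proposed new method: the diketoester should chelate divalent copper through the central ketone and the ester carbonyl, the allylsilane should then attack the exposed face of the central ketone with its CMe2 carbon because the developing positive charge is β to silicon, and silyl transfer to the copper alkoxide should release the catalyst and silyl ether 5, which the acidic work-up cleaves, so that C5 is set as R by the ligand; the closest known reaction types are the carbonyl-ene reaction of 2,3-diketoesters catalysed by the same [Cu(tBu-box)](SbF6)2 complex and the Hosomi–Sakurai allylation with γ,γ-disubstituted allylsilanes, and unlike an allylboronate the silane has no uncatalysed background reaction with the tricarbonyl.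

**Step 4**
Reactants: 6 methyl (2R)-2-hydroxy-4-methyl-2-(2-methylbut-3-en-2-yl)-3-oxopentanoate; 7 5-methylhex-4-enoic acid
Product: 9 methyl (2R)-4-methyl-2-(2-methylbut-3-en-2-yl)-2-[(5-methylhex-4-enoyl)oxy]-3-oxopentanoate, via 5-methylhex-4-enoyl chloride 8 (not isolated)
Conditions: 7, (COCl)2, DMF (cat.), CH2Cl2, 0 °C to rt, evaporate; then 6, Et3N, DMAP (1 equiv), toluene, 0 to 60 °C
Reagents that add atoms: none
Why: DMAP-mediated acylation of a hindered tertiary alcohol, in which the hydroxyl, acidified by the flanking ketone and ester, is captured by the acylpyridinium ion or by the ketene that Et3N generates from 8, both small enough to reach the congested oxygen; C5 is not touched.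

**Step 5**
Reactants: 9 methyl (2R)-4-methyl-2-(2-methylbut-3-en-2-yl)-2-[(5-methylhex-4-enoyl)oxy]-3-oxopentanoate
Product: 10 (5S)-4-hydroxy-3-(3-methylbut-2-en-1-yl)-5-(2-methylbut-3-en-2-yl)-5-(2-methylpropanoyl)furan-2(5H)-one
Conditions: LiN(SiMe3)2 (2.5 equiv), THF, −78 to 0 °C; then 1 M HCl
Reagents that add atoms: none
Why: Dieckmann condensation of the Lacey–Dieckmann type, in which the ester enolate of the acyloxy chain attacks the methyl ester on C5 and closes the five-membered lactone ring through the C1–C8 bond; aldol addition to the isobutyryl ketone can compete but is reversible, whereas loss of methoxide and deprotonation to the tetronate anion is not, so the equilibrium should drain to 10, and the quaternary C5 cannot epimerise (its descriptor changes only because the enol alters the priorities).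

**Step 6**
Reactants: 10 (5S)-4-hydroxy-3-(3-methylbut-2-en-1-yl)-5-(2-methylbut-3-en-2-yl)-5-(2-methylpropanoyl)furan-2(5H)-one
Product: 11 (5R)-3-bromo-3-(3-methylbut-2-en-1-yl)-5-(2-methylbut-3-en-2-yl)-5-(2-methylpropanoyl)furan-2,4(3H,5H)-dione (both epimers at the brominated carbon)
Conditions: NBS, CH2Cl2, −40 to 0 °C, dark; used at once
Reagents that add atoms: N-bromosuccinimide, O=C1CCC(=O)N1Br
Why: Electrophilic α-bromination of a fully enolised 1,3-dicarbonyl compound at carbon (the future C1) is far faster than attack of NBS on the isolated alkenes at low temperature in the dark; both epimers at the new C–Br centre form and are carried on together because step 7 passes through the planar radical.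

**Step 7**
Reactants: 11 (5R)-3-bromo-3-(3-methylbut-2-en-1-yl)-5-(2-methylbut-3-en-2-yl)-5-(2-methylpropanoyl)furan-2,4(3H,5H)-dione
Product: 12 (1R,3R,5R)-3-bromo-4,4-dimethyl-1-(3-methylbut-2-en-1-yl)-5-(2-methylpropanoyl)-6-oxabicyclo[3.2.1]octane-7,8-dione
Conditions: fac-Ir(ppy)3 (0.5 mol%), degassed MeCN (0.01 M), blue LEDs (450 nm), rt
Reagents that add atoms: none
Why: Excited fac-Ir(ppy)3 transfers an electron to the C1–Br bond, the planar C1 radical flanked by the C7 and C8 carbonyls adds to the unsubstituted vinyl terminus C2, and the secondary C3 radical abstracts bromine from a second molecule of 11, carrying a chain that the catalyst only has to initiate. The closest known reaction types are the atom-transfer radical cyclisation of α-halo-β-dicarbonyl compounds and the oxidative 6-endo cyclisation of cyclic β-keto esters bearing an α'-allyl group to bicyclo[3.2.1]octanones. The cyclohexanone ring (C1, C2, C3, C4, C5, C8) closes in the 6-endo-trig mode, as expected for a 2-oxohex-5-enyl radical. C1 is controlled by C5, since the tether reaches only the lactone face on which it stands and both epimers of 11 give the same radical; C3 is set by bromine delivery anti to the O6–C7 bridge and is of no consequence because step 8 regenerates the radical. The step needs 6-endo over 5-exo closure and cyclisation over intermolecular addition or reduction: the quaternary C4 blocks attack at C3, the 5-exo product would be a strained 2-oxabicyclo[2.2.1]heptane, and high dilution without a hydrogen donor suppresses the bimolecular paths.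

**Step 8**
Reactants: 12 (1R,3R,5R)-3-bromo-4,4-dimethyl-1-(3-methylbut-2-en-1-yl)-5-(2-methylpropanoyl)-6-oxabicyclo[3.2.1]octane-7,8-dione; 13 allyltributylstannane
Product: 14 (1R,3R,5R)-4,4-dimethyl-1-(3-methylbut-2-en-1-yl)-5-(2-methylpropanoyl)-3-(prop-2-en-1-yl)-6-oxabicyclo[3.2.1]octane-7,8-dione
Conditions: 13 (10 equiv), Et3B (0.5 equiv), air, benzene, rt
Reagents that add atoms: none
Why: Keck radical allylation, in which Bu3Sn• abstracts bromine, the C3 radical adds to 13 and expels Bu3Sn• to continue the chain, and because the O6–C7 lactone bridge covers the axial face the stannane should approach anti to it and place the allyl group equatorial (3R); initiation at room temperature and a large excess of 13 should keep β-scission of the C1–C2 bond, the reverse of step 7, slower than capture.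

**Step 9**
Reactants: 14 (1R,3R,5R)-4,4-dimethyl-1-(3-methylbut-2-en-1-yl)-5-(2-methylpropanoyl)-3-(prop-2-en-1-yl)-6-oxabicyclo[3.2.1]octane-7,8-dione; 15 2-methylbut-2-ene
Product: 16 (1R,3R,5R)-4,4-dimethyl-1,3-bis(3-methylbut-2-en-1-yl)-5-(2-methylpropanoyl)-6-oxabicyclo[3.2.1]octane-7,8-dione
Conditions: (H2IMes)(PCy3)Cl2Ru=CHPh (second-generation Grubbs catalyst, 5 mol%), 15 (large excess), CH2Cl2, 40 °C, sealed tube
Reagents that add atoms: none
Why: Olefin cross-metathesis of the terminal allyl group with 15 exchanges =CH2 for =CMe2 with loss of propene, the C1 prenyl group can only undergo degenerate exchange, the large excess of 15 should outrun ring closure between the two side chains, and no stereocentre is touched.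

**Compound list**
1 | methyl 4-methyl-3-oxopentanoate | CC(C)C(=O)CC(=O)OC | starting material
2 | methyl 2-diazo-4-methyl-3-oxopentanoate | CC(C)C(=O)C(=[N+]=[N-])C(=O)OC | intermediate
3 | methyl 4-methyl-2,3-dioxopentanoate | CC(C)C(=O)C(=O)C(=O)OC | intermediate
4 | trimethyl(3-methylbut-2-en-1-yl)silane | CC(C)=CC[Si](C)(C)C | starting material
5 | methyl (2R)-4-methyl-2-(2-methylbut-3-en-2-yl)-3-oxo-2-[(trimethylsilyl)oxy]pentanoate | C[Si](C)(C)O[C@](C(=O)C(C)C)(C(=O)OC)C(C)(C)C=C | intermediate
6 | methyl (2R)-2-hydroxy-4-methyl-2-(2-methylbut-3-en-2-yl)-3-oxopentanoate | O[C@](C(=O)C(C)C)(C(=O)OC)C(C)(C)C=C | intermediate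
7 | 5-methylhex-4-enoic acid | CC(C)=CCCC(=O)O | starting material
8 | 5-methylhex-4-enoyl chloride | CC(C)=CCCC(Cl)=O | intermediate
9 | methyl (2R)-4-methyl-2-(2-methylbut-3-en-2-yl)-2-[(5-methylhex-4-enoyl)oxy]-3-oxopentanoate | CC(C)=CCCC(=O)O[C@](C(=O)C(C)C)(C(=O)OC)C(C)(C)C=C | intermediate
10 | (5S)-4-hydroxy-3-(3-methylbut-2-en-1-yl)-5-(2-methylbut-3-en-2-yl)-5-(2-methylpropanoyl)furan-2(5H)-one | O=C1O[C@](C(=O)C(C)C)(C(O)=C1CC=C(C)C)C(C)(C)C=C | intermediate
11 | (5R)-3-bromo-3-(3-methylbut-2-en-1-yl)-5-(2-methylbut-3-en-2-yl)-5-(2-methylpropanoyl)furan-2,4(3H,5H)-dione, both epimers at the brominated carbon | CC(C)=CCC1(Br)C(=O)O[C@](C(=O)C(C)C)(C1=O)C(C)(C)C=C | intermediate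
12 | (1R,3R,5R)-3-bromo-4,4-dimethyl-1-(3-methylbut-2-en-1-yl)-5-(2-methylpropanoyl)-6-oxabicyclo[3.2.1]octane-7,8-dione (bromine equatorial, anti to the lactone bridge) | Br[C@@H]1C[C@@]2(CC=C(C)C)C(=O)O[C@](C(=O)C(C)C)(C2=O)C1(C)C | intermediate
13 | allyltributylstannane | C=CC[Sn](CCCC)(CCCC)CCCC | starting material
14 | (1R,3R,5R)-4,4-dimethyl-1-(3-methylbut-2-en-1-yl)-5-(2-methylpropanoyl)-3-(prop-2-en-1-yl)-6-oxabicyclo[3.2.1]octane-7,8-dione | C=CC[C@@H]1C[C@@]2(CC=C(C)C)C(=O)O[C@](C(=O)C(C)C)(C2=O)C1(C)C | intermediate
15 | 2-methylbut-2-ene | CC=C(C)C | starting material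
16 | (1R,3R,5R)-4,4-dimethyl-1,3-bis(3-methylbut-2-en-1-yl)-5-(2-methylpropanoyl)-6-oxabicyclo[3.2.1]octane-7,8-dione (CNP0231965.1) | CC(C)=CC[C@@H]1C[C@@]2(CC=C(C)C)C(=O)O[C@](C(=O)C(C)C)(C2=O)C1(C)C | target

**Step count**
Total: 9 steps. Longest linear sequence: 9 steps (1 to 16); 4, 7, 13 and 15 are purchased and enter directly.

**Steps most likely to fail**

Step 3 (proposed method). What may go wrong: poor facial discrimination at the central ketone, hydrogen transfer (ene pathway) instead of silyl loss, or sluggish bond formation between two fully substituted carbons. Fallback with known chemistry, from 3 back to 10: thermal γ-selective allylboration of 3 with 3-methylbut-2-enylboronic acid pinacol ester (toluene, rt) should give the racemic pinacol borate F1, hydrolysed on work-up to the racemic hydroxy ketoester F2. Steps 4 and 5 applied unchanged should give the racemic acyl ester F3 and the racemic tetronic acid F4. F4 is a strong vinylogous acid and is resolved by fractional crystallisation of its 1-phenylethylammonium salt F5 (the amine is taken as the enantiomer with which the (5S)-tetronate crystallises); acidification returns enantiopure 10.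

Step 7 (key step). What may go wrong: a short bromine-transfer chain, so that the C3 radical is oxidised by the tetravalent iridium formed at initiation and the cation suffers methyl migration from C4, or so that open-chain radicals add to prenyl groups of other molecules. Fallback, from 10 back to 14: iodination of 10 with N-iodosuccinimide (CH2Cl2, −40 °C) should give the iodo dione F6. Iodine-atom-transfer cyclisation under Bu3SnSnBu3 (10 mol%) and visible light in benzene, a chain with no electron-transfer oxidant present and with faster halogen hand-over, should give the bicyclic iodide F7. Allylation of F7 under the conditions of step 8 returns 14.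

Step 5. What may go wrong: the enolate closes on the isobutyryl ketone and the aldolate fails to revert, the ketone is enolised and takes the acyl group from oxygen, or liberated methoxide cleaves the non-enolisable β-keto ester. Fallback, from 6 back to 10: Steglich esterification of 6 with allyl hydrogen malonate (DCC, DMAP, CH2Cl2), which passes through a ketene and so tolerates the hindered alcohol, should give the mixed malonate F8. Its far more acidic methylene is enolised by DBU alone (MeCN, rt), conditions that remove neither ester nor ketone α-hydrogens, and Dieckmann closure should give the 3-(allyloxycarbonyl)tetronic acid F9. Pd(PPh3)4 (zerovalent palladium, THF, rt) then effects decarboxylative allyl transfer to the ring carbon to give the 3-allyl tetronic acid F10. Cross-metathesis of F10 with 15 under the conditions of step 9, in which the neopentyl vinyl group reacts far more slowly than the allyl group, returns 10.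

**Further compounds**
F1 | step 3 | racemic methyl 4-methyl-2-(2-methylbut-3-en-2-yl)-3-oxo-2-[(4,4,5,5-tetramethyl-1,3,2-dioxaborolan-2-yl)oxy]pentanoate | CC(C)C(=O)C(OB1OC(C)(C)C(C)(C)O1)(C(=O)OC)C(C)(C)C=C
F2 | step 3 | racemic methyl 2-hydroxy-4-methyl-2-(2-methylbut-3-en-2-yl)-3-oxopentanoate | OC(C(=O)C(C)C)(C(=O)OC)C(C)(C)C=C
F3 | step 3 | racemic methyl 4-methyl-2-(2-methylbut-3-en-2-yl)-2-[(5-methylhex-4-enoyl)oxy]-3-oxopentanoate | CC(C)=CCCC(=O)OC(C(=O)C(C)C)(C(=O)OC)C(C)(C)C=C
F4 | step 3 | racemic 4-hydroxy-3-(3-methylbut-2-en-1-yl)-5-(2-methylbut-3-en-2-yl)-5-(2-methylpropanoyl)furan-2(5H)-one | O=C1OC(C(=O)C(C)C)(C(O)=C1CC=C(C)C)C(C)(C)C=C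
F5 | step 3 | 1-phenylethylammonium salt of the (5S)-tetronate of 10 (the enantiopure amine is drawn without its stereodescriptor) | CC([NH3+])c1ccccc1.O=C1O[C@](C(=O)C(C)C)(C([O-])=C1CC=C(C)C)C(C)(C)C=C
F6 | step 7 | (5R)-3-iodo-3-(3-methylbut-2-en-1-yl)-5-(2-methylbut-3-en-2-yl)-5-(2-methylpropanoyl)furan-2,4(3H,5H)-dione, both epimers at the iodinated carbon | CC(C)=CCC1(I)C(=O)O[C@](C(=O)C(C)C)(C1=O)C(C)(C)C=C
F7 | step 7 | (1R,3R,5R)-3-iodo-4,4-dimethyl-1-(3-methylbut-2-en-1-yl)-5-(2-methylpropanoyl)-6-oxabicyclo[3.2.1]octane-7,8-dione | I[C@@H]1C[C@@]2(CC=C(C)C)C(=O)O[C@](C(=O)C(C)C)(C2=O)C1(C)C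
F8 | step 5 | methyl (2R)-2-{[3-(allyloxy)-3-oxopropanoyl]oxy}-4-methyl-2-(2-methylbut-3-en-2-yl)-3-oxopentanoate | C=CCOC(=O)CC(=O)O[C@](C(=O)C(C)C)(C(=O)OC)C(C)(C)C=C
F9 | step 5 | prop-2-en-1-yl (5S)-4-hydroxy-5-(2-methylbut-3-en-2-yl)-5-(2-methylpropanoyl)-2-oxo-2,5-dihydrofuran-3-carboxylate | O=C1O[C@](C(=O)C(C)C)(C(O)=C1C(=O)OCC=C)C(C)(C)C=C
F10 | step 5 | (5S)-4-hydroxy-5-(2-methylbut-3-en-2-yl)-5-(2-methylpropanoyl)-3-(prop-2-en-1-yl)furan-2(5H)-one | O=C1O[C@](C(=O)C(C)C)(C(O)=C1CC=C)C(C)(C)C=C
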